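A direct plan would cyclise (2E,6E)-farnesyl acetate A1 under a chiral proton source to the monocyclic acetate A2, extend A2 by allylic alkylation to the α-keto ester A3, set C3 by a catalytic Mukaiyama aldol with a thioacetate ketene acetal, reduce both acyl groups to the silyloxy dialdehyde A4, and close with enol acetylation, desilylation and acetylation in one flask.
Its weakest points would be three.
The proton-initiated monocyclisation would need more than one equivalent of a chiral acid, would have to stop after one ring and choose one of three alkene positions, and would leave the ring stereocentre to a face selectivity without close precedent.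
The twofold half-reduction of an ester and a thioester would have to stop at A4, a β-silyloxy dialdehyde that is prone to over-reduction and β-elimination and could not be stored.
The final enol acetylation of A4 would leave the C1=C2 geometry to a thermodynamic preference, would compete with E1cB loss of the C3 oxygen, and would be run on the most valuable material of the route.

**Plan of the new route**
The retrosynthesis cuts C3–C4 (Grignard reagent plus ynone), then C1–O (enol acetate from an ethynyl group through an (E)-alkenylboron), C5–C6 (alkenylalane plus oxirane, the alkenylalane from a ring-bearing alkyne and AlMe3) and the bond from the ring to C9 (Claisen rearrangement); the formyl carbon is unveiled last.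
Enabling feature: C3 is a carbinol carbon that carries a formyl carbon and the sp2 carbon C2 of an (E)-2-acetoxyvinyl group. The formyl carbon can therefore be C4 of a (4S)-2,2-dimethyl-1,3-dioxolane (a glycerate), whose ring oxygen binds magnesium and whose stereocentre steers the addition to C3 before its CH2O carbon is excised; C1=C2 can be an ethynyl group.
The only ring, the 2,6,6-trimethylcyclohexene, is never closed: it is bought as 2,4,4-trimethylcyclohex-2-en-1-one, and its stereocentre arises first, by enantioselective reduction and 1,3-chirality transfer in a [3,3] shift.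
The weak steps do not arise: there is no cationic cyclisation and no dialdehyde; the enol acetate geometry is fixed by a syn hydroboration and a stereoretentive C–O coupling, not by enolisation; the aldehyde appears once, in the last step, by glycol cleavage next to a quaternary carbon.

Key step: step 10

Assumption: 2,4,4-trimethylcyclohex-2-en-1-one and methyl (4S)-2,2-dimethyl-1,3-dioxolane-4-carboxylate are taken as commercial; locants C1–C9 are those of the nona-1,6-dien-1-yl acetate name of the target (C3 is the quaternary carbon), and ring and dioxolane atoms are named as such.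

Step 1
Reactants: 1 2,4,4-trimethylcyclohex-2-en-1-one
Product: 2 (1R)-2,4,4-trimethylcyclohex-2-en-1-ol
Conditions: (3aS)-1-methyl-3,3-diphenylhexahydropyrrolo[1,2-c][1,3,2]oxazaborole (10 mol %), BH3·SMe2 (0.6 equiv), THF, −20 °C; MeOH
Reagents that add atoms: none
Why: Corey–Bakshi–Shibata reduction, reliable for 2-substituted cyclohexenones: the ketone should bind the catalyst boron with its alkene arm as the large group, so that hydride from the N-bound borane reaches one face and sets the carbinol carbon as (R).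

Step 2
Reactants: 2 (1R)-2,4,4-trimethylcyclohex-2-en-1-ol; 3 triethyl orthoacetate
Product: 5 ethyl 2-[(1S)-2,6,6-trimethylcyclohex-2-en-1-yl]acetate, via ketene acetal 4 (not isolated)
Conditions: 3 (5 equiv), EtCO2H (5 mol %), 140 °C, ethanol distilled off
Reagents that add atoms: none
Why: Johnson–Claisen rearrangement: acid-catalysed exchange gives ketene acetal 4, whose suprafacial [3,3] shift delivers the CH2CO2Et carbon to ring C3 on the face that the C1–O bond leaves, so the carbinol configuration is transferred to the new ring stereocentre as (S) while the alkene moves into the 2,3-position of the product.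

Step 3
Reactants: 5 ethyl 2-[(1S)-2,6,6-trimethylcyclohex-2-en-1-yl]acetate
Product: 6 2-[(1S)-2,6,6-trimethylcyclohex-2-en-1-yl]ethan-1-ol
Conditions: LiAlH4, Et2O, 0 °C; H2O, aq. NaOH
Reagents that add atoms: none
Why: Ester reduction with LiAlH4 (hydride addition, loss of ethoxide, second hydride addition); the ring stereocentre and the alkene are not touched.

Step 4
Reactants: 6 2-[(1S)-2,6,6-trimethylcyclohex-2-en-1-yl]ethan-1-ol
Product: 7 (6S)-6-(2-iodoethyl)-1,5,5-trimethylcyclohex-1-ene
Conditions: I2, PPh3, imidazole, CH2Cl2, 0 °C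
Reagents that add atoms: iodine II
Why: Appel-type iodination: the alkoxyphosphonium ion formed from PPh3/I2 is displaced by iodide in an SN2 reaction at the primary carbon.

Step 5
Reactants: 7 (6S)-6-(2-iodoethyl)-1,5,5-trimethylcyclohex-1-ene; 8 lithium acetylide–ethane-1,2-diamine complex
Product: 9 (6S)-6-(but-3-yn-1-yl)-1,5,5-trimethylcyclohex-1-ene
Conditions: DMSO, 15 °C to rt
Reagents that add atoms: none
Why: SN2 alkylation of an acetylide by a primary iodide in DMSO, the standard route to terminal alkynes; the stereocentre is two carbons away.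

Step 6
Reactants: 9 (6S)-6-(but-3-yn-1-yl)-1,5,5-trimethylcyclohex-1-ene; 10 oxirane
Product: 13 (3E)-4-methyl-6-[(1S)-2,6,6-trimethylcyclohex-2-en-1-yl]hex-3-en-1-ol, via alkenylalane 11 (not isolated), via lithium alkenylalanate 12 (not isolated)
Conditions: AlMe3 (2 equiv), Zr(C5H5)2Cl2 (25 mol %), CH2Cl2, rt; volatiles removed, hexane; n-BuLi, 0 °C; 10, THF, 0 °C to rt; aq. HCl
Reagents that add atoms: trimethylaluminium C[Al](C)C
Why: Zirconium-catalysed carboalumination (Negishi) adds CH3 and Al syn across the terminal alkyne with Al on the terminal carbon, which fixes the (E)-trisubstituted alkene in alkenylalane 11; its ate complex 12 opens oxirane with retention at the alkenyl carbon, so three components are joined in one flask.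

Step 7
Reactants: 13 (3E)-4-methyl-6-[(1S)-2,6,6-trimethylcyclohex-2-en-1-yl]hex-3-en-1-ol
Product: 14 (6S)-6-[(3E)-6-iodo-3-methylhex-3-en-1-yl]-1,5,5-trimethylcyclohex-1-ene
Conditions: I2, PPh3, imidazole, CH2Cl2, 0 °C
Reagents that add atoms: iodine II
Why: Appel-type iodination of the primary homoallylic alcohol by SN2 displacement; the alkene geometry is not affected.

Step 8
Reactants: 15 methyl (4S)-2,2-dimethyl-1,3-dioxolane-4-carboxylate; 16 N,O-dimethylhydroxylamine hydrochloride
Product: 17 (4S)-N-methoxy-N,2,2-trimethyl-1,3-dioxolane-4-carboxamide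
Conditions: 16 (1.5 equiv), i-PrMgCl (3 equiv), THF, −20 °C; aq. NH4Cl
Reagents that add atoms: none
Why: Weinreb amide formation by attack of the magnesium amide of N,O-dimethylhydroxylamine on the ester at −20 °C, conditions under which the α-alkoxy stereocentre of a glycerate should not epimerise.

Step 9
Reactants: 17 (4S)-N-methoxy-N,2,2-trimethyl-1,3-dioxolane-4-carboxamide; 18 ethynyl(trimethyl)silane
Product: 20 1-[(4S)-2,2-dimethyl-1,3-dioxolan-4-yl]-3-(trimethylsilyl)prop-2-yn-1-one, via lithium silylacetylide 19 (not isolated)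
Conditions: 18, n-BuLi, THF, −78 °C; then 17, −78 to 0 °C; aq. NH4Cl
Reagents that add atoms: none
Why: Weinreb ketone synthesis: acetylide 19 adds once because the chelated tetrahedral adduct persists until work-up, giving the ynone with the dioxolane stereocentre intact.

Step 10
Reactants: 14 (6S)-6-[(3E)-6-iodo-3-methylhex-3-en-1-yl]-1,5,5-trimethylcyclohex-1-ene; 20 1-[(4S)-2,2-dimethyl-1,3-dioxolan-4-yl]-3-(trimethylsilyl)prop-2-yn-1-one
Product: 24 (3R,6E)-3-[(4S)-2,2-dimethyl-1,3-dioxolan-4-yl]-7-methyl-9-[(1S)-2,6,6-trimethylcyclohex-2-en-1-yl]non-6-en-1-yn-3-ol, via alkyllithium 21 (not isolated), via alkylmagnesium bromide 22 (not isolated), via silylalkynol 23 (not isolated)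
Conditions: 14, t-BuLi (2.1 equiv), Et2O, −78 °C; MgBr2·OEt2 (1.5 equiv), −78 to −20 °C; 20, CH2Cl2, −78 °C; then MeOH, K2CO3, rt; aq. NH4Cl
Reagents that add atoms: none
Why: Iodine–lithium exchange at −78 °C gives the homoallylic alkyllithium 21 without touching the alkene geometry, and MgBr2 turns it into Grignard reagent 22, whose magnesium bridges the ketone oxygen and dioxolane O3 on the α-carbon of ynone 20 in a five-membered Cram chelate (reaction type: chelation-controlled 1,2-addition of a Grignard reagent to an α-alkoxy ketone, precedented for ketones whose α-oxygen is part of a dioxolane). In this chelate the two faces of the carbonyl differ by the dioxolane C4–H against the dioxolane C5 methylene, so the chain should enter from the hydrogen side and create C3 as (R); the controlling element is the (4S) dioxolane carbon, a stereocentre that is not in the target and is cut out in step 14. No ring is closed; the step forms the C3–C4 bond, joins the C16 and C11 halves, and places the latent C1, C2 and formyl carbon around the new carbinol centre. It needs 1,2- over 1,4-addition, which a copper-free magnesium reagent at −78 °C and the silyl group on the far alkyne carbon should secure, and face selectivity, which the non-coordinating solvent CH2Cl2 and the small, linear alkynyl substituent (no second donor, no steric competition) should favour. Methanolic K2CO3 then removes the alkyne silyl group in the same flask, and a minor C3 epimer, being a diastereomer with an adjacent stereocentre, should be removable by chromatography at this stage.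

Step 11
Reactants: 24 (3R,6E)-3-[(4S)-2,2-dimethyl-1,3-dioxolan-4-yl]-7-methyl-9-[(1S)-2,6,6-trimethylcyclohex-2-en-1-yl]non-6-en-1-yn-3-ol
Product: 25 (3R,6E)-3-[(4S)-2,2-dimethyl-1,3-dioxolan-4-yl]-7-methyl-9-[(1S)-2,6,6-trimethylcyclohex-2-en-1-yl]non-6-en-1-yn-3-yl acetate
Conditions: Ac2O, Et3N, 4-(dimethylamino)pyridine (0.5 equiv), CH2Cl2, rt to 40 °C
Reagents that add atoms: acetic anhydride CC(=O)OC(C)=O
Why: 4-(Dimethylamino)pyridine-catalysed acyl transfer to the tertiary propargylic alcohol; no bond to C3 is broken, so C3 stays (R).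

Step 12
Reactants: 25 (3R,6E)-3-[(4S)-2,2-dimethyl-1,3-dioxolan-4-yl]-7-methyl-9-[(1S)-2,6,6-trimethylcyclohex-2-en-1-yl]non-6-en-1-yn-3-yl acetate
Product: 27 potassium {(1E,3R,6E)-3-(acetyloxy)-3-[(4S)-2,2-dimethyl-1,3-dioxolan-4-yl]-7-methyl-9-[(1S)-2,6,6-trimethylcyclohex-2-en-1-yl]nona-1,6-dien-1-yl}trifluoroborate, via pinacol alkenylboronate 26 (not isolated)
Conditions: pinacolborane (1.5 equiv), (C6H11)2BH (10 mol %), THF, rt; then KHF2, MeOH/H2O, rt
Reagents that add atoms: pinacolborane [H]B1OC(C)(C)C(C)(C)O1; potassium hydrogen difluoride [K+].F[H-]F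
Why: Dicyclohexylborane-catalysed hydroboration of the terminal alkyne with pinacolborane is a syn addition that places boron on C1 (anti-Markovnikov, reinforced by the quaternary C3) and so gives the (E)-alkenylboronate 26, which KHF2 converts into the trifluoroborate; the trisubstituted alkenes are too hindered to react.

Step 13
Reactants: 27 potassium {(1E,3R,6E)-3-(acetyloxy)-3-[(4S)-2,2-dimethyl-1,3-dioxolan-4-yl]-7-methyl-9-[(1S)-2,6,6-trimethylcyclohex-2-en-1-yl]nona-1,6-dien-1-yl}trifluoroborate
Product: 28 (1E,3R,6E)-3-(acetyloxy)-3-[(4S)-2,2-dimethyl-1,3-dioxolan-4-yl]-7-methyl-9-[(1S)-2,6,6-trimethylcyclohex-2-en-1-yl]nona-1,6-dien-1-yl acetate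
Conditions: AcOH (2 equiv), CuBr (10 mol %), 4-(dimethylamino)pyridine (20 mol %), 4 Å molecular sieves, O2 (1 atm), MeCN, 60 °C
Reagents that add atoms: acetic acid CC(=O)O
Why: Copper-catalysed oxidative C–O coupling of an alkenyltrifluoroborate with a carboxylic acid (Chan–Lam type): transmetalation, oxidation to trivalent copper and reductive elimination all keep the alkene geometry, so the (E)-alkenylboron gives the (E)-enol acetate.

Step 14
Reactants: 28 (1E,3R,6E)-3-(acetyloxy)-3-[(4S)-2,2-dimethyl-1,3-dioxolan-4-yl]-7-methyl-9-[(1S)-2,6,6-trimethylcyclohex-2-en-1-yl]nona-1,6-dien-1-yl acetate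
Product: 30 (1E,3R,6E)-3-(acetyloxy)-3-formyl-7-methyl-9-[(1S)-2,6,6-trimethylcyclohex-2-en-1-yl]nona-1,6-dien-1-yl acetate (CNP0244145.1), via diol 29 (not isolated)
Conditions: H5IO6 (1.5 equiv), EtOAc, 0 °C to rt
Reagents that add atoms: none
Why: Periodic acid in ethyl acetate first hydrolyses the terminal isopropylidene acetal and then cleaves the freed 1,2-diol 29 (glycol cleavage), which removes dioxolane C5 as formaldehyde and turns dioxolane C4 into the formyl carbon; C3 carries no hydrogen and cannot epimerise, and periodate does not attack the alkenes.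

**Compound list**
1 | 2,4,4-trimethylcyclohex-2-en-1-one | CC1=CC(C)(C)CCC1=O | starting material
2 | (1R)-2,4,4-trimethylcyclohex-2-en-1-ol | O[C@H]1C(C)=CC(C)(C)CC1 | intermediate
3 | triethyl orthoacetate | CCOC(C)(OCC)OCC | starting material
4 | (6R)-6-[(1-ethoxyethenyl)oxy]-1,3,3-trimethylcyclohex-1-ene | C=C(OCC)O[C@H]1C(C)=CC(C)(C)CC1 | intermediate
5 | ethyl 2-[(1S)-2,6,6-trimethylcyclohex-2-en-1-yl]acetate | CCOC(=O)C[C@@H]1C(C)=CCCC1(C)C | intermediate
6 | 2-[(1S)-2,6,6-trimethylcyclohex-2-en-1-yl]ethan-1-ol | OCC[C@@H]1C(C)=CCCC1(C)C | intermediate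
7 | (6S)-6-(2-iodoethyl)-1,5,5-trimethylcyclohex-1-ene | ICC[C@@H]1C(C)=CCCC1(C)C | intermediate
8 | lithium acetylide–ethane-1,2-diamine complex | [Li+].[C-]#C.NCCN | starting material
9 | (6S)-6-(but-3-yn-1-yl)-1,5,5-trimethylcyclohex-1-ene | C#CCC[C@@H]1C(C)=CCCC1(C)C | intermediate
10 | oxirane | C1CO1 | starting material
11 | dimethyl{(1E)-2-methyl-4-[(1S)-2,6,6-trimethylcyclohex-2-en-1-yl]but-1-en-1-yl}alumane | C[Al](C)/C=C(\C)CC[C@@H]1C(C)=CCCC1(C)C | intermediate
12 | lithium butyl(dimethyl){(1E)-2-methyl-4-[(1S)-2,6,6-trimethylcyclohex-2-en-1-yl]but-1-en-1-yl}aluminate | [Li+].CCCC[Al-](C)(C)/C=C(\C)CC[C@@H]1C(C)=CCCC1(C)C | intermediate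
13 | (3E)-4-methyl-6-[(1S)-2,6,6-trimethylcyclohex-2-en-1-yl]hex-3-en-1-ol | OCC/C=C(\C)CC[C@@H]1C(C)=CCCC1(C)C | intermediate
14 | (6S)-6-[(3E)-6-iodo-3-methylhex-3-en-1-yl]-1,5,5-trimethylcyclohex-1-ene | ICC/C=C(\C)CC[C@@H]1C(C)=CCCC1(C)C | intermediate
15 | methyl (4S)-2,2-dimethyl-1,3-dioxolane-4-carboxylate | COC(=O)[C@@H]1COC(C)(C)O1 | starting material
16 | N,O-dimethylhydroxylamine hydrochloride | CNOC.Cl | starting material
17 | (4S)-N-methoxy-N,2,2-trimethyl-1,3-dioxolane-4-carboxamide | CON(C)C(=O)[C@@H]1COC(C)(C)O1 | intermediate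
18 | ethynyl(trimethyl)silane | C#C[Si](C)(C)C | starting material
19 | lithium (trimethylsilyl)acetylide | [Li]C#C[Si](C)(C)C | intermediate
20 | 1-[(4S)-2,2-dimethyl-1,3-dioxolan-4-yl]-3-(trimethylsilyl)prop-2-yn-1-one | C[Si](C)(C)C#CC(=O)[C@@H]1COC(C)(C)O1 | intermediate
21 | {(3E)-4-methyl-6-[(1S)-2,6,6-trimethylcyclohex-2-en-1-yl]hex-3-en-1-yl}lithium | [Li]CC/C=C(\C)CC[C@@H]1C(C)=CCCC1(C)C | intermediate
22 | bromo{(3E)-4-methyl-6-[(1S)-2,6,6-trimethylcyclohex-2-en-1-yl]hex-3-en-1-yl}magnesium | Br[Mg]CC/C=C(\C)CC[C@@H]1C(C)=CCCC1(C)C | intermediate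
23 | (3R,6E)-3-[(4S)-2,2-dimethyl-1,3-dioxolan-4-yl]-7-methyl-1-(trimethylsilyl)-9-[(1S)-2,6,6-trimethylcyclohex-2-en-1-yl]non-6-en-1-yn-3-ol | C[Si](C)(C)C#C[C@](O)(CC/C=C(\C)CC[C@@H]1C(C)=CCCC1(C)C)[C@@H]2COC(C)(C)O2 | intermediate
24 | (3R,6E)-3-[(4S)-2,2-dimethyl-1,3-dioxolan-4-yl]-7-methyl-9-[(1S)-2,6,6-trimethylcyclohex-2-en-1-yl]non-6-en-1-yn-3-ol | C#C[C@](O)(CC/C=C(\C)CC[C@@H]1C(C)=CCCC1(C)C)[C@@H]2COC(C)(C)O2 | intermediate
25 | (3R,6E)-3-[(4S)-2,2-dimethyl-1,3-dioxolan-4-yl]-7-methyl-9-[(1S)-2,6,6-trimethylcyclohex-2-en-1-yl]non-6-en-1-yn-3-yl acetate | C#C[C@](OC(C)=O)(CC/C=C(\C)CC[C@@H]1C(C)=CCCC1(C)C)[C@@H]2COC(C)(C)O2 | intermediate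
26 | (1E,3R,6E)-3-[(4S)-2,2-dimethyl-1,3-dioxolan-4-yl]-7-methyl-1-(4,4,5,5-tetramethyl-1,3,2-dioxaborolan-2-yl)-9-[(1S)-2,6,6-trimethylcyclohex-2-en-1-yl]nona-1,6-dien-3-yl acetate | CC1(C)OB(OC1(C)C)/C=C/[C@](OC(C)=O)(CC/C=C(\C)CC[C@@H]2C(C)=CCCC2(C)C)[C@@H]3COC(C)(C)O3 | intermediate
27 | potassium {(1E,3R,6E)-3-(acetyloxy)-3-[(4S)-2,2-dimethyl-1,3-dioxolan-4-yl]-7-methyl-9-[(1S)-2,6,6-trimethylcyclohex-2-en-1-yl]nona-1,6-dien-1-yl}trifluoroborate | [K+].F[B-](F)(F)/C=C/[C@](OC(C)=O)(CC/C=C(\C)CC[C@@H]1C(C)=CCCC1(C)C)[C@@H]2COC(C)(C)O2 | intermediate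
28 | (1E,3R,6E)-3-(acetyloxy)-3-[(4S)-2,2-dimethyl-1,3-dioxolan-4-yl]-7-methyl-9-[(1S)-2,6,6-trimethylcyclohex-2-en-1-yl]nona-1,6-dien-1-yl acetate | CC(=O)O/C=C/[C@](OC(C)=O)(CC/C=C(\C)CC[C@@H]1C(C)=CCCC1(C)C)[C@@H]2COC(C)(C)O2 | intermediate
29 | (1E,3R,6E)-3-(acetyloxy)-3-[(1S)-1,2-dihydroxyethyl]-7-methyl-9-[(1S)-2,6,6-trimethylcyclohex-2-en-1-yl]nona-1,6-dien-1-yl acetate | CC(=O)O/C=C/[C@](OC(C)=O)(CC/C=C(\C)CC[C@@H]1C(C)=CCCC1(C)C)[C@@H](O)CO | intermediate
30 | (1E,3R,6E)-3-(acetyloxy)-3-formyl-7-methyl-9-[(1S)-2,6,6-trimethylcyclohex-2-en-1-yl]nona-1,6-dien-1-yl acetate (CNP0244145.1) | CC(=O)O/C=C/[C@@](C=O)(CC/C=C(\C)CC[C@@H]1C(C)=CCCC1(C)C)OC(C)=O | target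

**Step count**
Total: 14 steps. Longest linear sequence: 12 steps (steps 1–7 and 10–14); the dioxolane branch (steps 8 and 9) joins in step 10.

**Steps most likely to fail**
Step 10. The process at risk is face discrimination in the addition to ynone 20, where a chelated and a non-chelated transition state could compete; conjugate addition and α-deprotonation of 20 are lesser threats. The fallback reverses the order of bond formation at C3, so that the non-chelated (polar Felkin–Anh) mode becomes the productive one with the same dioxolane. It sets out from iodide 14 and amide 17: alkyllithium 21 acylates 17 to give the saturated ketone (4E)-1-[(4S)-2,2-dimethyl-1,3-dioxolan-4-yl]-5-methyl-7-[(1S)-2,6,6-trimethylcyclohex-2-en-1-yl]hept-4-en-1-one F1. A non-chelating alkynyl nucleophile, [(trimethylsilyl)ethynyl]tris(propan-2-olato)titanium F2 (from 19 and ClTi(Oi-Pr)3, THF, −78 °C), then adds anti to the dioxolane C4–O bond. With the chain already in place and the alkyne as the incoming group, this mode should lead to the same (3R) carbinol 23, and the fallback comes back to the route at 24 after K2CO3/MeOH.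

Step 13. The processes at risk are slow transmetalation of the hindered alkenyltrifluoroborate to copper and competing protodeboronation. The fallback replaces the boron nucleophile by a vinyl electrophile and sets out from propargylic acetate 25. Hydrozirconation with Zr(C5H5)2(H)Cl and iodinolysis with I2 would give (1E,3R,6E)-3-[(4S)-2,2-dimethyl-1,3-dioxolan-4-yl]-1-iodo-7-methyl-9-[(1S)-2,6,6-trimethylcyclohex-2-en-1-yl]nona-1,6-dien-3-yl acetate F3. Ullmann-type vinylic substitution with copper acetate CuOAc (monovalent copper) in pyridine, a substitution that keeps the alkene geometry, comes back to the route at enol acetate 28.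

Step 14. The processes at risk are migration of the C3 acetyl group to the neighbouring secondary hydroxyl of transient diol 29, which would stop the cleavage, and acid-induced loss of the enol acetate. The fallback exchanges the last two operations, so that the enol acetate never meets acid or periodate, and sets out from trifluoroborate 27. Aqueous acetic acid removes the acetonide to give potassium {(1E,3R,6E)-3-(acetyloxy)-3-[(1S)-1,2-dihydroxyethyl]-7-methyl-9-[(1S)-2,6,6-trimethylcyclohex-2-en-1-yl]nona-1,6-dien-1-yl}trifluoroborate F4. NaIO4 at pH 7 cleaves the glycol to potassium {(1E,3R,6E)-3-(acetyloxy)-3-formyl-7-methyl-9-[(1S)-2,6,6-trimethylcyclohex-2-en-1-yl]nona-1,6-dien-1-yl}trifluoroborate F5. The copper-catalysed acetoxylation of step 13, applied to F5, comes back to the route at target 30.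

**Further compounds**
F1 | step 10 | (4E)-1-[(4S)-2,2-dimethyl-1,3-dioxolan-4-yl]-5-methyl-7-[(1S)-2,6,6-trimethylcyclohex-2-en-1-yl]hept-4-en-1-one | O=C(CC/C=C(\C)CC[C@@H]1C(C)=CCCC1(C)C)[C@@H]2COC(C)(C)O2
F2 | step 10 | [(trimethylsilyl)ethynyl]tris(propan-2-olato)titanium | CC(C)O[Ti](OC(C)C)(OC(C)C)C#C[Si](C)(C)C
F3 | step 13 | (1E,3R,6E)-3-[(4S)-2,2-dimethyl-1,3-dioxolan-4-yl]-1-iodo-7-methyl-9-[(1S)-2,6,6-trimethylcyclohex-2-en-1-yl]nona-1,6-dien-3-yl acetate | I/C=C/[C@](OC(C)=O)(CC/C=C(\C)CC[C@@H]1C(C)=CCCC1(C)C)[C@@H]2COC(C)(C)O2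
F4 | step 14 | potassium {(1E,3R,6E)-3-(acetyloxy)-3-[(1S)-1,2-dihydroxyethyl]-7-methyl-9-[(1S)-2,6,6-trimethylcyclohex-2-en-1-yl]nona-1,6-dien-1-yl}trifluoroborate | [K+].F[B-](F)(F)/C=C/[C@](OC(C)=O)(CC/C=C(\C)CC[C@@H]1C(C)=CCCC1(C)C)[C@@H](O)CO
F5 | step 14 | potassium {(1E,3R,6E)-3-(acetyloxy)-3-formyl-7-methyl-9-[(1S)-2,6,6-trimethylcyclohex-2-en-1-yl]nona-1,6-dien-1-yl}trifluoroborate | [K+].F[B-](F)(F)/C=C/[C@@](C=O)(CC/C=C(\C)CC[C@@H]1C(C)=CCCC1(C)C)OC(C)=O
A1 | direct plan | (2E,6E)-farnesyl acetate | CC(=O)OC/C=C(\C)CC/C=C(\C)CCC=C(C)C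
A2 | direct plan | (2E)-3-methyl-5-[(1S)-2,6,6-trimethylcyclohex-2-en-1-yl]pent-2-en-1-yl acetate | CC(=O)OC/C=C(\C)CC[C@@H]1C(C)=CCCC1(C)C
A3 | direct plan | ethyl (5E)-6-methyl-2-oxo-8-[(1S)-2,6,6-trimethylcyclohex-2-en-1-yl]oct-5-enoate | CCOC(=O)C(=O)CC/C=C(\C)CC[C@@H]1C(C)=CCCC1(C)C
A4 | direct plan | (2R)-2-{(3E)-4-methyl-6-[(1S)-2,6,6-trimethylcyclohex-2-en-1-yl]hex-3-en-1-yl}-2-(trimethylsilyloxy)butanedial | O=CC[C@@](C=O)(CC/C=C(\C)CC[C@@H]1C(C)=CCCC1(C)C)O[Si](C)(C)C
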